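The vessel holds a solid substrate that goes into solution over the earlier runs, and product readings in those runs lie close to zero, so express them on a scale that makes a small amount of product legible.

| flask | solid substrate | reagent | free catalyst | second catalyst | remark | time |
|---|---|---|---|---|---|---|
| eta | 0.032 M | 0.024 M | 0.32 mM | 3.2 mM | run made earlier |  |
| beta | 0.032 M | 0.036 M | 0.32 mM | 3.2 mM | run made earlier |  |
| theta | 0.032 M | 0.048 M | 0.48 mM | 3.2 mM | run made earlier |  |
| flask | 0.032 M | 0.0480 M | 0.32 mM | 3.2 mM |  | 80 min |

| run | time / min | product / % | solid substrate / % | starting material / % |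
|---|---|---|---|---|
| eta | 4.00 | 0 | 96 | 7 |
| eta | 12.0 | 0 | 90 | 13 |
| eta | 20.0 | 1 | 75 | 15 |
| eta | 30.0 | 1 | 73 | 20 |
| eta | 50.0 | 0 | 60 | 30 |
| beta | 10.0 | 3 | 90 | 9 |
| beta | 20.0 | 0 | 84 | 15 |
| beta | 30.0 | 0 | 78 | 21 |
| beta | 40.0 | 0 | 70 | 29 |
| beta | 50.0 | 0 | 60 | 28 |
| theta | 10.0 | 0 | 92 | 6 |
| theta | 20.0 | 3 | 79 | 17 |
| theta | 30.0 | 2 | 73 | 19 |
| theta | 40.0 | 0 | 68 | 25 |
| theta | 50.0 | 0 | 61 | 29 |

(scatter of a reading: 2 percentage points)

- given per volume of solution although it is solid: solid substrate
- at the start none of the solid substrate is in solution
- starting material means what is dissolved; the solid is not counted in it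

- concentration of product at 80 min, in M
- concentration of solid substrate at 80 min, in M
- concentration of starting material at 80 min, in M
- concentration of reagent at 80 min, in M

Count turnovers: divide c_product by the charged c_second catalyst. Full conversion takes 10.0 turnovers; call this ratio of charged solid substrate to charged second catalyst the turnover demand. Multiplied by a product share, it gives the turnovers made.

Average the 8 product readings from 30.0 min onward in eta, beta and theta:

mean product = 0.375% at a mean time of 40.0 min, or 0.0375 turnovers

Object at once: the standard error of that mean is 0.71 percentage points, larger than the mean itself, so treat this figure as a rough start.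

Next, object that time has to be carried to 80 min. Take the gap, meaning the charge minus solid, dissolved and product readings. Its mean reads 4.33% at 30.0 min and 10.7% at 50.0 min, which gives a read power of time:

m = ln(gap ratio)/ln(time ratio) = 1.76

Assume product, fed from the gap, grows with one power more:

turnovers at 80 min = 0.255

Object finally that these readings had a mean charge of 0.0375 M of reagent, less than this flask's 0.0480 M. Theta's readings also carry 0.48 mM of free catalyst against this flask's 0.32 mM; leave that uncorrected, so the estimate stays rough. For reagent, assume proportion:

turnovers = 0.326, so c_product = 0.00104 M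

The forecast expects less product than my reckoning, with 6.000 × 10⁻⁴ M of product, 0.013 M of solid substrate, 0.015 M of starting material and 0.046 M of reagent, and calls dissolution “the main visible process”.

The flask gives 0.00111 M of product, 0.0132 M of solid substrate, 0.0124 M of starting material and 0.0469 M of reagent.

    starting material + free catalyst ⇌ free catalyst + open intermediate (K = 8.55, k = 33.3 /M/min)
    second catalyst + open intermediate ⇌ catalyst intermediate (K = 2.77 /M, k = 9.45 /M/min)
    reagent + catalyst intermediate → second catalyst + product (k = 20.5 /M/min)
    solid substrate ⇌ starting material, rate k4*(cs4 - [starting material]) while solid is left; crystals form when [starting material] > cs4 (solubility = 31.0 mM, k = 0.0101 /min)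

At 80.0 min the flask's product is 3.46% of the solid charged, or 0.346 turnovers of the demand of 10.0. Now charge a neighbour flask with 0.012 M of reagent, a quarter of the flask's charge. That charge covers 3.75 turnovers, fewer than the demand, so by charge reagent is the limiting reagent of that neighbour. Proportion from the flask gives 0.0865 turnovers. The neighbour flask reaches 1.13% product, or 0.113 turnovers, with 0.0116 M of reagent remaining.

(Readings and results are calculated for substances that don't exist.)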